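**Retrosynthetic overview**
- The strategy rests on ring C (O1, C2, C3, C4, C4a, C8a). It lies between ring A (O1 on C8a, free hydroxyl on C7, methoxy on C6: a resorcinol pattern), the arylacetyl unit C4–C3–ring B, and the single carbon C2.
- Cutting C4–C4a, C2–C3 and O1–C2 in one operation gives 4-methoxybenzene-1,3-diol, 3,4,5-trimethoxyphenylacetic acid and DMF (source of C2).
- The diol comes from isovanillin by Baeyer–Villiger oxidation and formate cleavage; the hydroxyl created there is the one that becomes O1.
- Rings A and B are bought intact. Ring C is the only ring formed; it closes in the last step, which gives the target with the C7 hydroxyl free.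

Key step: step 3

Remark: the target is achiral and its only non-benzenoid C=C bond is endocyclic, so no stereochemical element has to be set; the diol is made rather than bought because it is costly and air-sensitive.

**Route**

Step 1
Reactants: 1 isovanillin (3-hydroxy-4-methoxybenzaldehyde)
Product: 2 3-hydroxy-4-methoxyphenyl formate
Conditions: mCPBA, CH2Cl2, 0 °C to rt; cold aq Na2SO3/NaHCO3 wash; crude product carried on
Reagents that add atoms: mCPBA (3-chloroperoxybenzoic acid), OOC(=O)c1cccc(Cl)c1
Why: Baeyer–Villiger oxidation, in which the electron-rich aryl group (para to the methoxy group) should migrate to oxygen in preference to hydride and give the aryl formate, while the free phenol meta to the formyl group takes no part.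

Step 2
Reactants: 2 3-hydroxy-4-methoxyphenyl formate
Product: 3 4-methoxybenzene-1,3-diol
Conditions: cat. conc. HCl, degassed MeOH, rt, Ar; evaporate
Reagents that add atoms: none
Why: Acid-catalysed transesterification (methanolysis) of the labile aryl formate should release the phenol and volatile methyl formate, and the acidic, oxygen-free medium spares the oxidation-prone 1,2,4-trioxygenated ring.

Step 3
Reactants: 3 4-methoxybenzene-1,3-diol; 4 3,4,5-trimethoxyphenylacetic acid; 5 N,N-dimethylformamide
Product: 8 7-hydroxy-6-methoxy-3-(3,4,5-trimethoxyphenyl)-4H-chromen-4-one, via deoxybenzoin 6 (not isolated), via enaminone 7 (not isolated)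
Conditions: BF3·OEt2 (neat), 85 °C, Ar; cool, DMF, then MeSO2Cl in DMF, 50 to 70 °C; ice–water
Reagents that add atoms: none
Why: BF3·OEt2 activates acid 4 and Friedel–Crafts C-acylates diol 3 (directly or by O-acylation and Fries shift) to form C4–C4a, giving deoxybenzoin 6, which stays coordinated to boron through its ortho-hydroxy ketone unit. The chloromethyleneiminium salt generated from DMF 5 and MeSO2Cl then attacks the enolised benzylic carbon (Vilsmeier-type C-formylation, C2–C3) to give enaminone 7, present in the acidic medium as its O-coordinated iminium form. Once the boron chelate opens and the aryl–carbonyl bond rotates, the ortho oxygen adds to the iminium carbon (O1–C2; 6-exo-trig at C=N+, equally 6-endo-trig if counted on the enaminone C=C, both favoured), and loss of dimethylamine aromatises the pyranone. The closest known reaction type is the one-pot BF3·OEt2 acylation and DMF/MeSO2Cl cyclisation of resorcinols with arylacetic acids to 7-hydroxyisoflavones. No stereocentre is formed. The step needs acylation at the one ring carbon that is ortho to the 1-hydroxyl and para to the 3-hydroxyl (future C4a) and closure through the ortho oxygen only: the carbon between the hydroxyls is hindered, the carbon next to the methoxy group is meta to both hydroxyls, and the C7 hydroxyl is para to the carbonyl (a vinylogous acid) and cannot reach C2, so it stays free.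

**Compound list**
1 | isovanillin (3-hydroxy-4-methoxybenzaldehyde) | COc1ccc(C=O)cc1O | starting material
2 | 3-hydroxy-4-methoxyphenyl formate | COc1ccc(OC=O)cc1O | intermediate
3 | 4-methoxybenzene-1,3-diol | COc1ccc(O)cc1O | intermediate
4 | 3,4,5-trimethoxyphenylacetic acid | COc1cc(CC(=O)O)cc(OC)c1OC | starting material
5 | N,N-dimethylformamide | CN(C)C=O | starting material
6 | 1-(2,4-dihydroxy-5-methoxyphenyl)-2-(3,4,5-trimethoxyphenyl)ethan-1-one (deoxybenzoin) | COc1cc(C(=O)Cc2cc(OC)c(OC)c(OC)c2)c(O)cc1O | intermediate
7 | (E)-3-(dimethylamino)-1-(2,4-dihydroxy-5-methoxyphenyl)-2-(3,4,5-trimethoxyphenyl)prop-2-en-1-one (enaminone; drawn E, the push–pull alkene equilibrates and either geometry closes) | COc1cc(C(=O)/C(=C/N(C)C)c2cc(OC)c(OC)c(OC)c2)c(O)cc1O | intermediate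
8 | 7-hydroxy-6-methoxy-3-(3,4,5-trimethoxyphenyl)-4H-chromen-4-one | COc1cc2c(=O)c(-c3cc(OC)c(OC)c(OC)c3)coc2cc1O | target

**Step count**
Total steps: 3. Longest linear sequence: 3 (1 → 2 → 3 → 8); 4 and 5 are purchased.

**Steps most likely to fail**

Step 3. The first stage may suffer competing acylation of the electron-rich trimethoxyphenyl ring of a second molecule of 4. The second stage may suffer incomplete C-formylation or closure, with formylation or sulfonylation of the free hydroxyl. Either leaves a mixture that the one-pot format cannot clean up. The fallback separates the two events and uses different electrophiles. It sets out from 3: Houben–Hoesch reaction with commercial 3,4,5-trimethoxyphenylacetonitrile (ZnCl2, dry HCl, Et2O, 0 °C) should precipitate 1-(2,4-dihydroxy-5-methoxyphenyl)-2-(3,4,5-trimethoxyphenyl)ethan-1-iminium chloride F1, which is filtered free of neutral by-products. Hydrolysis in hot water should give deoxybenzoin 6, now isolated and crystallised. Ring closure with triethyl orthoformate, pyridine and catalytic piperidine at reflux then returns to the route at 8.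

Step 1. The peracid may oxidise the unprotected, electron-rich phenol ring to quinonoid material instead of attacking only the aldehyde. The fallback masks the phenol and sets out from 1. Benzylation (BnBr, K2CO3, DMF) should give 3-(benzyloxy)-4-methoxybenzaldehyde F2. Baeyer–Villiger oxidation (mCPBA, CH2Cl2) should give 3-(benzyloxy)-4-methoxyphenyl formate F3. Methanolysis (cat. K2CO3, MeOH) should give 3-(benzyloxy)-4-methoxyphenol F4. Hydrogenolysis (H2, Pd/C, EtOAc) returns to the route at 3.

Step 2. The liberated diol may be oxidised by air during concentration, and residual 3-chlorobenzoic acid is hard to remove from so polar a compound. The fallback purifies through a stable derivative and sets out from 2. After the methanolysis the residue is not purified but acetylated at once (Ac2O, pyridine, cat. DMAP) to 4-methoxy-1,3-phenylene diacetate F5, which is non-polar, air-stable and can be chromatographed or crystallised. Deacetylation with catalytic HCl in degassed MeOH under argon and evaporation of the volatiles returns to the route at 3, which is charged directly to step 3.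

**Further compounds**
F1 | step 3 | 1-(2,4-dihydroxy-5-methoxyphenyl)-2-(3,4,5-trimethoxyphenyl)ethan-1-iminium chloride | COc1cc(C(=[NH2+])Cc2cc(OC)c(OC)c(OC)c2)c(O)cc1O.[Cl-]
F2 | step 1 | 3-(benzyloxy)-4-methoxybenzaldehyde | COc1ccc(C=O)cc1OCc1ccccc1
F3 | step 1 | 3-(benzyloxy)-4-methoxyphenyl formate | COc1ccc(OC=O)cc1OCc1ccccc1
F4 | step 1 | 3-(benzyloxy)-4-methoxyphenol | COc1ccc(O)cc1OCc1ccccc1
F5 | step 2 | 4-methoxy-1,3-phenylene diacetate | COc1ccc(OC(C)=O)cc1OC(C)=O
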